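The plan keeps ring A of the lower isoflavan unit dearomatised until the end. In that ring O1 on C8a lies ortho to the alkyl-bearing C4a and meta to the C7 hydroxyl, so C8a is the β-carbon of a para-quinol whose carbonyl is C7 and whose carbinol carbon is C4a. One acid-mediated operation lets the side-chain primary alcohol add to this cyclohexadienone (oxa-Michael, O1–C8a) and expels water, closing the pyran ring and creating the resorcinol ring at once. The precursor is a 4-alkyl-4-hydroxycyclohexa-2,5-dienone obtained from a para-alkylphenol; a biomimetic Friedel–Crafts union, an asymmetric transfer hydrogenation and an Evans alkylation supply the skeleton and the three stereocentres.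

Key step: step 12

Remark on names: U stands for the (3S,4R)-7-(benzyloxy)-3-[2-(benzyloxy)-4-methoxyphenyl]chroman-4-yl group. Chroman numbering is used for both isoflavan units; the "upper" unit is the one that carries the aryl group on C4, the "lower" unit is the one whose pyran ring is closed last.
Assumption: 4-[(tert-butyldimethylsilyl)oxy]benzyl bromide (15) is taken as a catalogue reagent.

Step 1
Reactants: 1 2-bromo-5-methoxyphenol
Product: 2 2-(benzyloxy)-1-bromo-4-methoxybenzene
Conditions: BnBr, K2CO3, DMF, rt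
Reagents that add atoms: benzyl bromide, BrCc1ccccc1
Why: Williamson etherification, the phenoxide displacing bromide from the benzylic carbon in an SN2 reaction.

Step 2
Reactants: 3 7-hydroxychroman-4-one
Product: 4 7-(benzyloxy)chroman-4-one
Conditions: BnBr, K2CO3, acetone, reflux
Reagents that add atoms: benzyl bromide, BrCc1ccccc1
Why: Williamson etherification of the only phenol; the mild carbonate base leaves the chromanone ring intact.

Step 3
Reactants: 4 7-(benzyloxy)chroman-4-one; 2 2-(benzyloxy)-1-bromo-4-methoxybenzene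
Product: 5 rac-7-(benzyloxy)-3-[2-(benzyloxy)-4-methoxyphenyl]chroman-4-one
Conditions: Pd2(dba)3 (2.5 mol%), t-Bu3P·HBF4 (10 mol%), NaOtBu, THF, 60 °C
Reagents that add atoms: none
Why: Palladium-catalysed α-arylation of a ketone enolate (oxidative addition of 2 to zerovalent palladium, enolate binding, reductive elimination); the ortho-substituted aryl group should stop the reaction at monoarylation, and C3 is left racemic on purpose because step 4 equilibrates it.

Step 4
Reactants: 5 rac-7-(benzyloxy)-3-[2-(benzyloxy)-4-methoxyphenyl]chroman-4-one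
Product: 6 (3S,4S)-7-(benzyloxy)-3-[2-(benzyloxy)-4-methoxyphenyl]chroman-4-ol
Conditions: RuCl[(S,S)-TsDPEN](p-cymene) (2 mol%), HCO2H/Et3N (5:2), EtOAc, 40 °C
Reagents that add atoms: none
Why: Noyori asymmetric transfer hydrogenation under dynamic kinetic resolution: Et3N racemises the acidic C3 centre while the (S,S)-configured ruthenium hydride should reduce one ketone enantiomer to the cis alcohol, so the catalyst sets C4 as S (by analogy with aryl alkyl ketones) and the cis preference thereby fixes C3 as S.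

Step 5
Reactants: 2 2-(benzyloxy)-1-bromo-4-methoxybenzene; 7 diethyl malonate
Product: 8 diethyl 2-[2-(benzyloxy)-4-methoxyphenyl]malonate
Conditions: Pd(OAc)2 (2 mol%), t-Bu3P·HBF4 (4 mol%), K3PO4, toluene, 80 °C
Reagents that add atoms: none
Why: Palladium-catalysed arylation of a malonate enolate (Hartwig–Buchwald type), which tolerates ortho-alkoxy aryl bromides.

Step 6
Reactants: 8 diethyl 2-[2-(benzyloxy)-4-methoxyphenyl]malonate
Product: 10 2-[2-(benzyloxy)-4-methoxyphenyl]acetic acid, via arylmalonic acid 9 (not isolated)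
Conditions: NaOH, EtOH/H2O, reflux; then HCl to pH 1, 80 °C
Reagents that add atoms: sodium hydroxide, [Na+].[OH-]
Why: Saponification of both esters followed by thermal decarboxylation of the arylmalonic acid through its cyclic six-membered transition state.

Step 7
Reactants: 10 2-[2-(benzyloxy)-4-methoxyphenyl]acetic acid; 11 (S)-4-benzyl-2-oxazolidinone
Product: 13 (4S)-4-benzyl-3-{2-[2-(benzyloxy)-4-methoxyphenyl]acetyl}oxazolidin-2-one, via pivalic mixed anhydride 12 (not isolated)
Conditions: PivCl, Et3N, THF, −20 °C; then LiCl, 11, −20 °C → rt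
Reagents that add atoms: none
Why: N-acylation of the oxazolidinone by a mixed anhydride under LiCl/Et3N activation, attack occurring at the less hindered arylacetyl carbonyl.

Step 8
Reactants: 6 (3S,4S)-7-(benzyloxy)-3-[2-(benzyloxy)-4-methoxyphenyl]chroman-4-ol; 13 (4S)-4-benzyl-3-{2-[2-(benzyloxy)-4-methoxyphenyl]acetyl}oxazolidin-2-one
Product: 14 (4S)-4-benzyl-3-{2-[2-(benzyloxy)-4-methoxy-5-U-phenyl]acetyl}oxazolidin-2-one
Conditions: 13 (3 equiv), BF3·OEt2 (20 mol%), 4 Å MS, CH2Cl2, −78 → −30 °C, slow addition of 6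
Reagents that add atoms: none
Why: SN1 Friedel–Crafts alkylation that mirrors the presumed biogenesis: the acid ionises the C4 hydroxyl to a benzylic cation stabilised by O1 and the 7-benzyloxy group, the arene of 13 attacks through C5 (para to its benzyloxy, ortho to its methoxy group), and approach anti to the C3 aryl group should give the 3,4-trans (4R) centre by substrate control, whichever C4 epimer of 6 is used.

Step 9
Reactants: 14 (4S)-4-benzyl-3-{2-[2-(benzyloxy)-4-methoxy-5-U-phenyl]acetyl}oxazolidin-2-one; 15 4-[(tert-butyldimethylsilyl)oxy]benzyl bromide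
Product: 16 (4S)-4-benzyl-3-{(2S)-2-[2-(benzyloxy)-4-methoxy-5-U-phenyl]-3-[4-(tert-butyldimethylsilyloxy)phenyl]propanoyl}oxazolidin-2-one
Conditions: NaHMDS, THF, −78 °C; then 15, −78 → −40 °C
Reagents that add atoms: none
Why: Evans asymmetric alkylation: the chelated Z sodium enolate is benzylated on the face opposite the benzyl group of the (S)-auxiliary, which for an α-aryl imide corresponds to the 2S centre (the later C3 of the lower unit).

Step 10
Reactants: 16 (4S)-4-benzyl-3-{(2S)-2-[2-(benzyloxy)-4-methoxy-5-U-phenyl]-3-[4-(tert-butyldimethylsilyloxy)phenyl]propanoyl}oxazolidin-2-one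
Product: 18 4-{(2S)-2-[2-(benzyloxy)-4-methoxy-5-U-phenyl]-3-hydroxypropyl}phenol, via silyl ether alcohol 17 (not isolated)
Conditions: LiBH4, MeOH (2 equiv), THF, 0 °C → rt; then 2 M NaOH, MeOH, rt; HCl work-up
Reagents that add atoms: none
Why: Reductive cleavage of the N-acyloxazolidinone by LiBH4 gives the primary alcohol and frees the auxiliary; only after the centre is no longer α to a carbonyl is hydroxide added, which cleaves the aryl silyl ether (aryloxide leaving group at silicon) without risk of epimerisation.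

Step 11
Reactants: 18 4-{(2S)-2-[2-(benzyloxy)-4-methoxy-5-U-phenyl]-3-hydroxypropyl}phenol
Product: 20 4-{(2S)-2-[2-(benzyloxy)-4-methoxy-5-U-phenyl]-3-hydroxypropyl}-4-hydroxycyclohexa-2,5-dien-1-one, via hydroperoxide 19 (not isolated)
Conditions: Oxone (2KHSO5·KHSO4·K2SO4), NaHCO3, MeCN/H2O, rt; then aq. Na2S2O3
Reagents that add atoms: Oxone (potassium peroxymonosulfate, whose singlet oxygen supplies the carbinol oxygen), [K+].[O-]S(=O)(=O)OO
Why: Oxidative dearomatisation of a para-alkylphenol: singlet oxygen released from the peroxymonosulfate adds para to the free phenol to give the 4-hydroperoxy dienone, which thiosulfate reduces to the para-quinol; benzyl aryl ethers and the primary alcohol should be inert, and this oxidant does not induce the spiro-etherification that iodine-based oxidants would cause with the free alcohol.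

Step 12
Reactants: 20 4-{(2S)-2-[2-(benzyloxy)-4-methoxy-5-U-phenyl]-3-hydroxypropyl}-4-hydroxycyclohexa-2,5-dien-1-one
Product: 22 (3S)-3-[2-(benzyloxy)-4-methoxy-5-U-phenyl]chroman-7-ol, via bicyclic oxa-Michael adduct 21 (not isolated)
Conditions: TsOH·H2O (20 mol%), CH2Cl2, 0 °C → 40 °C
Reagents that add atoms: none
Why: Protonation of the cross-conjugated dienone makes its β-carbons electrophilic and the tethered primary hydroxyl adds to one of them, forming O1–C8a and the cis-fused bicycle 21; acid-catalysed enolisation of 21 then gives an arene hydrate that loses the C4a hydroxyl as water and aromatises to the 7-hydroxychroman. The closest known reactions are the intramolecular oxa-Michael cyclisation of hydroxyalkyl para-quinols (the rengyolone and cleroindicin type) and the acid-promoted dehydrative aromatisation of Michael adducts of para-quinols to meta-substituted phenols. The only ring closed is the pyran ring of the lower isoflavan, in the 6-exo-trig mode. No permanent stereocentre is created: the transient centres C4a and C8a are erased on aromatisation, so attack on either diastereotopic enone arm converges on the same product, and C3 is untouched because it carries no acidifying group. The step needs O-attack at the β-carbon to win over the 1,2-alkyl shift of the quinol (dienone–phenol rearrangement) and over arene attack; this should be secured by the six-membered transition state, by the mild sulfonic acid (the 1,2-shift needs strong acid) and by the fact that the only arene carbon within reach, C6' of the lower ring B, is meta to both of its oxygens.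

Step 13
Reactants: 22 (3S)-3-[2-(benzyloxy)-4-methoxy-5-U-phenyl]chroman-7-ol
Product: 23 (3S,4R)-3-(2-hydroxy-4-methoxyphenyl)-4-{4-hydroxy-5-[(3S)-7-hydroxychroman-3-yl]-2-methoxyphenyl}chroman-7-ol
Conditions: H2 (1 atm), Pd/C, EtOAc/MeOH, rt
Reagents that add atoms: none
Why: Hydrogenolysis of the three benzyl aryl ethers over palladium on carbon; the chroman C–O bonds (aryl–O–CH2) and the benzylic C–C bonds are not cleaved.

Compound list (U as defined above)

1 | 2-bromo-5-methoxyphenol | COc1ccc(Br)c(O)c1 | starting material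
2 | 2-(benzyloxy)-1-bromo-4-methoxybenzene | COc1ccc(Br)c(OCc2ccccc2)c1 | intermediate
3 | 7-hydroxychroman-4-one | O=C1CCOc2cc(O)ccc12 | starting material
4 | 7-(benzyloxy)chroman-4-one | O=C1CCOc2cc(OCc3ccccc3)ccc12 | intermediate
5 | rac-7-(benzyloxy)-3-[2-(benzyloxy)-4-methoxyphenyl]chroman-4-one | COc1ccc(C2COc3cc(OCc4ccccc4)ccc3C2=O)c(OCc2ccccc2)c1 | intermediate
6 | (3S,4S)-7-(benzyloxy)-3-[2-(benzyloxy)-4-methoxyphenyl]chroman-4-ol (cis) | COc1ccc([C@H]2COc3cc(OCc4ccccc4)ccc3[C@H]2O)c(OCc2ccccc2)c1 | intermediate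
7 | diethyl malonate | CCOC(=O)CC(=O)OCC | starting material
8 | diethyl 2-[2-(benzyloxy)-4-methoxyphenyl]malonate | CCOC(=O)C(C(=O)OCC)c1ccc(OC)cc1OCc1ccccc1 | intermediate
9 | 2-[2-(benzyloxy)-4-methoxyphenyl]malonic acid | OC(=O)C(C(O)=O)c1ccc(OC)cc1OCc1ccccc1 | intermediate
10 | 2-[2-(benzyloxy)-4-methoxyphenyl]acetic acid | OC(=O)Cc1ccc(OC)cc1OCc1ccccc1 | intermediate
11 | (S)-4-benzyl-2-oxazolidinone | O=C1N[C@@H](Cc2ccccc2)CO1 | starting material
12 | 2-[2-(benzyloxy)-4-methoxyphenyl]acetic pivalic anhydride | CC(C)(C)C(=O)OC(=O)Cc1ccc(OC)cc1OCc1ccccc1 | intermediate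
13 | (4S)-4-benzyl-3-{2-[2-(benzyloxy)-4-methoxyphenyl]acetyl}oxazolidin-2-one | COc1ccc(CC(=O)N2C(=O)OC[C@@H]2Cc2ccccc2)c(OCc2ccccc2)c1 | intermediate
14 | (4S)-4-benzyl-3-{2-[2-(benzyloxy)-4-methoxy-5-U-phenyl]acetyl}oxazolidin-2-one | COc1ccc([C@H]2COc3cc(OCc4ccccc4)ccc3[C@@H]2c2cc(CC(=O)N3C(=O)OC[C@@H]3Cc3ccccc3)c(OCc3ccccc3)cc2OC)c(OCc2ccccc2)c1 | intermediate
15 | 4-[(tert-butyldimethylsilyl)oxy]benzyl bromide | CC(C)(C)[Si](C)(C)Oc1ccc(CBr)cc1 | starting material
16 | (4S)-4-benzyl-3-{(2S)-2-[2-(benzyloxy)-4-methoxy-5-U-phenyl]-3-[4-(tert-butyldimethylsilyloxy)phenyl]propanoyl}oxazolidin-2-one | COc1ccc([C@H]2COc3cc(OCc4ccccc4)ccc3[C@@H]2c2cc([C@H](Cc3ccc(O[Si](C)(C)C(C)(C)C)cc3)C(=O)N3C(=O)OC[C@@H]3Cc3ccccc3)c(OCc3ccccc3)cc2OC)c(OCc2ccccc2)c1 | intermediate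
17 | (2S)-2-[2-(benzyloxy)-4-methoxy-5-U-phenyl]-3-[4-(tert-butyldimethylsilyloxy)phenyl]propan-1-ol | COc1ccc([C@H]2COc3cc(OCc4ccccc4)ccc3[C@@H]2c2cc([C@H](Cc3ccc(O[Si](C)(C)C(C)(C)C)cc3)CO)c(OCc3ccccc3)cc2OC)c(OCc2ccccc2)c1 | intermediate
18 | 4-{(2S)-2-[2-(benzyloxy)-4-methoxy-5-U-phenyl]-3-hydroxypropyl}phenol | COc1ccc([C@H]2COc3cc(OCc4ccccc4)ccc3[C@@H]2c2cc([C@H](Cc3ccc(O)cc3)CO)c(OCc3ccccc3)cc2OC)c(OCc2ccccc2)c1 | intermediate
19 | 4-{(2S)-2-[2-(benzyloxy)-4-methoxy-5-U-phenyl]-3-hydroxypropyl}-4-hydroperoxycyclohexa-2,5-dien-1-one | COc1ccc([C@H]2COc3cc(OCc4ccccc4)ccc3[C@@H]2c2cc([C@H](CC3(OO)C=CC(=O)C=C3)CO)c(OCc3ccccc3)cc2OC)c(OCc2ccccc2)c1 | intermediate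
20 | 4-{(2S)-2-[2-(benzyloxy)-4-methoxy-5-U-phenyl]-3-hydroxypropyl}-4-hydroxycyclohexa-2,5-dien-1-one | COc1ccc([C@H]2COc3cc(OCc4ccccc4)ccc3[C@@H]2c2cc([C@H](CC3(O)C=CC(=O)C=C3)CO)c(OCc3ccccc3)cc2OC)c(OCc2ccccc2)c1 | intermediate
21 | (3S,4aS,8aS)-3-[2-(benzyloxy)-4-methoxy-5-U-phenyl]-4a-hydroxy-2,3,4,4a,8,8a-hexahydro-7H-chromen-7-one (drawn as one of the two cis-fused C4a/C8a diastereomers; both lead to 22) | COc1ccc([C@H]2COc3cc(OCc4ccccc4)ccc3[C@@H]2c2cc([C@H]3CO[C@H]4CC(=O)C=C[C@@]4(O)C3)c(OCc3ccccc3)cc2OC)c(OCc2ccccc2)c1 | intermediate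
22 | (3S)-3-[2-(benzyloxy)-4-methoxy-5-U-phenyl]chroman-7-ol | COc1ccc([C@H]2COc3cc(OCc4ccccc4)ccc3[C@@H]2c2cc([C@H]3COc4cc(O)ccc4C3)c(OCc3ccccc3)cc2OC)c(OCc2ccccc2)c1 | intermediate
23 | (3S,4R)-3-(2-hydroxy-4-methoxyphenyl)-4-{4-hydroxy-5-[(3S)-7-hydroxychroman-3-yl]-2-methoxyphenyl}chroman-7-ol | COc1ccc([C@H]2COc3cc(O)ccc3[C@@H]2c2cc([C@H]3COc4cc(O)ccc4C3)c(O)cc2OC)c(O)c1 | target

Total step count: 13. Longest linear sequence: 10 steps (1, 5, 6, 7, 8, 9, 10, 11, 12, 13).

Steps most likely to fail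

1. Step 12 (key step). The reversible oxa-Michael adduct may revert, the quinol may undergo the acid-induced 1,2-alkyl shift instead, or the sequence may stall at the hydrated bicycle without aromatising. The fallback forms the same O1–C8a bond by palladium-catalysed intramolecular etherification of an aryl bromide, a closure known from enantioselective isoflavan synthesis. It sets out from 14 and comes back at 23. Commercial 2-bromo-4-hydroxybenzaldehyde would be benzylated (BnBr, K2CO3) to 4-(benzyloxy)-2-bromobenzaldehyde F1, reduced (NaBH4) to [4-(benzyloxy)-2-bromophenyl]methanol F2 and converted (PBr3) into 4-(benzyloxy)-2-bromobenzyl bromide F3. Evans alkylation of 14 with F3 (NaHMDS, −78 °C) should give the bromoaryl imide F4, and LiBH4 the bromo alcohol F5. Cyclisation with Pd(OAc)2, 2-(di-tert-butylphosphino)-1,1'-binaphthyl and Cs2CO3 in toluene at 80 °C should give the tetra-O-benzyl ether F6, and hydrogenolysis over Pd/C would deliver 23.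

2. Step 11. The oxidant may attack the benzyloxy-rich rings, the lipophilic phenol may react sluggishly in the aqueous medium, or the hydroperoxide or quinol may be lost by premature reaction of the free side-chain alcohol. The fallback switches to a two-electron phenol oxidation with the side-chain oxygen blocked. It sets out from 17 (step 10 stopped before the NaOH stage) and comes back at 20. Acetylation (Ac2O, pyridine) would give the silyl ether acetate F7, and TBAF buffered with AcOH the phenol acetate F8. PhI(OAc)2 in MeCN/H2O at 0 °C should give the para-quinol acetate F9, the ester preventing spiro-etherification. Methanolysis (K2CO3, MeOH, 0 °C) would return 20, possibly already partly cyclised to 21, and step 12 follows unchanged.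

3. Step 8. The cation from 6 may be consumed by self-alkylation through the electron-rich rings of a second molecule of 6, the imide carbonyls may tie up the Lewis acid, and loss of H-3 from the cation (isoflav-3-ene formation followed by re-protonation) would erode the C3 configuration. The fallback moves the coupling to a cheap nucleophile without Lewis-basic groups, used in large excess so that capture outruns both processes, and builds the side chain afterwards. It sets out from 6 and 2 and comes back at 14. Compound 6 would be added slowly to 2 (10 equiv) with BF3·OEt2 (10 mol%) in CH2Cl2 at −78 °C to give (3S,4R)-7-(benzyloxy)-4-[4-(benzyloxy)-5-bromo-2-methoxyphenyl]-3-[2-(benzyloxy)-4-methoxyphenyl]chroman F10. Malonate arylation as in step 5 should give the diethyl arylmalonate F11, and saponification with decarboxylation as in step 6 the arylacetic acid F12. Acylation of 11 as in step 7 would then give 14.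

Further compounds

F1 | step 12 | 4-(benzyloxy)-2-bromobenzaldehyde | O=Cc1ccc(OCc2ccccc2)cc1Br
F2 | step 12 | [4-(benzyloxy)-2-bromophenyl]methanol | OCc1ccc(OCc2ccccc2)cc1Br
F3 | step 12 | 4-(benzyloxy)-2-bromobenzyl bromide | BrCc1ccc(OCc2ccccc2)cc1Br
F4 | step 12 | (4S)-4-benzyl-3-{(2S)-2-[2-(benzyloxy)-4-methoxy-5-U-phenyl]-3-[4-(benzyloxy)-2-bromophenyl]propanoyl}oxazolidin-2-one | COc1ccc([C@H]2COc3cc(OCc4ccccc4)ccc3[C@@H]2c2cc([C@H](Cc3ccc(OCc4ccccc4)cc3Br)C(=O)N3C(=O)OC[C@@H]3Cc3ccccc3)c(OCc3ccccc3)cc2OC)c(OCc2ccccc2)c1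
F5 | step 12 | (2S)-2-[2-(benzyloxy)-4-methoxy-5-U-phenyl]-3-[4-(benzyloxy)-2-bromophenyl]propan-1-ol | COc1ccc([C@H]2COc3cc(OCc4ccccc4)ccc3[C@@H]2c2cc([C@H](Cc3ccc(OCc4ccccc4)cc3Br)CO)c(OCc3ccccc3)cc2OC)c(OCc2ccccc2)c1
F6 | step 12 | (3S)-7-(benzyloxy)-3-[2-(benzyloxy)-4-methoxy-5-U-phenyl]chroman | COc1ccc([C@H]2COc3cc(OCc4ccccc4)ccc3[C@@H]2c2cc([C@H]3COc4cc(OCc5ccccc5)ccc4C3)c(OCc3ccccc3)cc2OC)c(OCc2ccccc2)c1
F7 | step 11 | (2S)-2-[2-(benzyloxy)-4-methoxy-5-U-phenyl]-3-[4-(tert-butyldimethylsilyloxy)phenyl]propyl acetate | COc1ccc([C@H]2COc3cc(OCc4ccccc4)ccc3[C@@H]2c2cc([C@H](Cc3ccc(O[Si](C)(C)C(C)(C)C)cc3)COC(C)=O)c(OCc3ccccc3)cc2OC)c(OCc2ccccc2)c1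
F8 | step 11 | (2S)-2-[2-(benzyloxy)-4-methoxy-5-U-phenyl]-3-(4-hydroxyphenyl)propyl acetate | COc1ccc([C@H]2COc3cc(OCc4ccccc4)ccc3[C@@H]2c2cc([C@H](Cc3ccc(O)cc3)COC(C)=O)c(OCc3ccccc3)cc2OC)c(OCc2ccccc2)c1
F9 | step 11 | (2S)-2-[2-(benzyloxy)-4-methoxy-5-U-phenyl]-3-(1-hydroxy-4-oxocyclohexa-2,5-dien-1-yl)propyl acetate | COc1ccc([C@H]2COc3cc(OCc4ccccc4)ccc3[C@@H]2c2cc([C@H](CC3(O)C=CC(=O)C=C3)COC(C)=O)c(OCc3ccccc3)cc2OC)c(OCc2ccccc2)c1
F10 | step 8 | (3S,4R)-7-(benzyloxy)-4-[4-(benzyloxy)-5-bromo-2-methoxyphenyl]-3-[2-(benzyloxy)-4-methoxyphenyl]chroman | COc1ccc([C@H]2COc3cc(OCc4ccccc4)ccc3[C@@H]2c2cc(Br)c(OCc3ccccc3)cc2OC)c(OCc2ccccc2)c1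
F11 | step 8 | diethyl 2-[2-(benzyloxy)-4-methoxy-5-U-phenyl]malonate | COc1ccc([C@H]2COc3cc(OCc4ccccc4)ccc3[C@@H]2c2cc(C(C(=O)OCC)C(=O)OCC)c(OCc3ccccc3)cc2OC)c(OCc2ccccc2)c1
F12 | step 8 | 2-[2-(benzyloxy)-4-methoxy-5-U-phenyl]acetic acid | COc1ccc([C@H]2COc3cc(OCc4ccccc4)ccc3[C@@H]2c2cc(CC(=O)O)c(OCc3ccccc3)cc2OC)c(OCc2ccccc2)c1
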